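# Proposed total synthesis of bis-5,5-nortrachelogenin by a stereoretentive double Baeyer–Villiger oxidation

Conventions: lactone atoms are numbered O1, C2 (carbonyl), C3, C4, C5. Rings A and A′ are the guaiacyl rings on the C3 methylene arms. Rings B and B′ are the two linked guaiacyl rings on the C4 methylene arms. Compounds are numbered 1–25 in the order in which they first appear in the steps.

Remark on protecting groups: the phenols are carried as benzyl ethers as far as diketone 21 and as acetates through the peracid step. Diketone 23, the substrate of the key step, therefore differs from 21 only in its phenol protecting groups.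

Remark on 20: it is drawn as the 3,4-trans keto tautomer. Its enol and its C3 epimer are expected to be present as well, which is immaterial because C3 becomes planar in step 13.

## Analysis of the target

Bis-5,5-nortrachelogenin (25) is a C2-symmetric dimer of two 3-hydroxy-3,4-bis(arylmethyl)oxolan-2-ones in which rings B and B′ are joined C5–C5′, ortho to their phenolic hydroxyls, whereas rings A and A′ are not linked. Each lactone has two adjacent stereocentres, C3 (R), a fully substituted carbinol next to the lactone carbonyl, and C4 (R), and both halves have the same absolute configuration. The two arylmethyl groups are trans across C3–C4, so the tertiary hydroxyl is cis to the C4 arm. The biaryl axis carries only the two hydroxyls and two hydrogens in its ortho positions and should rotate freely, so it adds no stereochemical element. The sensitive groups are four phenols (two of them a 2,2′-biphenol that is easily oxidised), two γ-lactones that open in base, and four electron-rich arenes. The difficulty is the quaternary carbinol at C3, whose oxygen lies on the face shared with the neighbouring C4 arm, and every stereo-defining event has to succeed twice in one molecule, so any imperfect selectivity is multiplied. The strategy rests on the C3–O bond being syn to the C4–CH2(ring B) bond: that arm sends a carbon electrophile to the opposite face of a planar C3 enolate that already bears an acetyl group. The acetyl is thereby left on the side of the arm, and its carbon is then exchanged for oxygen with retention.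

## Retrosynthetic reasoning

**25 from 24.** The last operation only unmasks. Six acyl C–O bonds (four aryl acetates and the two tertiary C3 acetates) are cut, which leads from target 25 back to hexaacetate 24. With all six hydroxyls under one kind of protecting group, a single transesterification ends the synthesis. No stereocentre is at risk, because C3 has no hydrogen and C4 is not α to a carbonyl.

**24 from 23.** The two C3–O bonds are traced back to two C3–C(acetyl) bonds, so 24 comes from bis(methyl ketone) 23 by a double Baeyer–Villiger oxidation. The cut is made here because an oxidant approaching a C3 enolate of a 3,4-bis(arylmethyl) lactone has to come in on the side of the C4 arm. Its facial selectivity would then depend on the conformations of two flexible arms, and it would have to be right at both lactones. Exchanging carbon for oxygen with retention turns the problem into placing a carbon substituent on that face, which an alkylation from the open face does indirectly. The forward reaction must insert oxygen on the C3 side of each ketone and must not touch the arenes.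

**23 from 22 from 21.** The aryl acetates of 23 come from tetraphenol 22, and 22 from tetrabenzyl ether 21. Benzyl ethers are the right choice for the hydride and amide-base steps that precede 21. In the peracid step, however, a 1,2-dialkoxyarene would be a competing nucleophile. Acetates lower the electron density of all four rings and leave in the same final methanolysis as the C3 acetates.

**21 from 20 and 17.** The two C3–CH2(ring A) bonds are cut, giving bis(β-keto lactone) 20 and benzylic bromide 17. The stabilised enolate of 20 is flat at C3 and its only facial bias is the C4 arm. The bromide should therefore enter anti to that arm, leaving the acetyl cis to it. This is the step that fixes the C3 configuration of the target.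

**20 from 14.** The two C3–C(O)CH3 bonds are cut, giving bis-lactone 14. A Claisen-type C-acylation of the lactone enolates supplies the carbon that will later become the acetate.

**14 from 13 from 12.** The lactone O1–C2 bonds are opened to hydroxy tert-butyl esters 13, and the primary alcohols of 13 are traced to the imide carbonyls of 12. The two carbonyls of each succinate are different by construction. LiBH4 reduces only the imide, and the tert-butyl ester then closes the ring under acid.

**12 from 10 and 5.** The two C4–CH2(ring B) bonds are cut. Two enolates of succinate imide 10 are alkylated by bis(benzylic bromide) 5. The auxiliary sets both C4 centres and makes any stereoisomeric by-product a separable diastereomer.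

**10 from 7 and 8, and 7 from 6.** Imide 10 comes from mono-tert-butyl succinate 7 and auxiliary 8, and 7 from succinic anhydride 6.

**5 from 4, 3, 2 and 1.** The C5–C5′ biaryl bond is made first, by oxidative dimerisation of two molecules of vanillin 1 to 2. The molecule is symmetrical, so no cross-coupling is needed. The aldehydes of 2 become the bromomethyl groups through benzyl ether 3 and diol 4.

**17 from 16 from 15.** Bromide 17 comes from O-benzylvanillin 15 by reduction to alcohol 16 and bromination.

## Alternatives that were turned down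

**Alternative 1:** The C3–CH2(ring A) bonds are cut last, from a lactone that already carries the C3 oxygen. In the forward key step the bis(α-hydroxy lactone) A1 is deprotonated four times with LiN(SiMe3)2, and both alkoxide–enolates are C-benzylated by bromide 17 anti to the C4 arms to give tetra-O-benzyl bis-5,5-nortrachelogenin A2.

- For: it is the shortest plan. The product A2 is one hydrogenolysis away from 25, and no peracid is used near the arenes. It relies on the same facial bias of the C4 arm as the chosen route.
- Against: the nucleophile is a tetralithiated species of high molecular weight, whose aggregation and solubility are hard to foresee. Each site offers an alkoxide oxygen as a competing nucleophile toward a reactive benzylic bromide. The second alkylation must take place on an intermediate that already holds one quaternary centre and three negative charges. A1 also has to be made first, by oxidising the enolates of 14 or from chiral-pool material.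
- Comparison: Alternative 1 is stronger on step count and on oxidant tolerance. The chosen strategy offers instead a quaternary centre built by carbonate-mediated alkylation of a neutral β-keto lactone, without a polyanion. The carbinol configuration can also be secured and purified at the stage of ketone 21, before a stereospecific step converts it.

**Alternative 2:** The C4–CH2(ring B) bonds are cut on an acyclic hydroxy diester from the chiral pool. In the forward key step two alkoxide–enolates of dimethyl (R)-malate A3 displace both bromides of 5 to give the tetramethyl bis(arylmethyl)malate A4, each new centre anti to its hydroxyl.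

- For: the C4 configuration comes from the chiral pool without an auxiliary. The C3 oxygen is present from the first step, and the same bromide 5 is used.
- Against: A4 is not yet a lactone. In each half the ester at C4 must be reduced in the presence of the ester next to the hydroxyl, which is the one that hydroxyl-directed reductions activate, so a differentiation sequence is needed. The anti selectivity of each alkylation counts twice. The C3–CH2(ring A) bonds are still missing and would have to be made by the alkylation of Alternative 1 on A1, with its uncertainties.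
- Comparison: Alternative 2 is stronger on the source of chirality. The chosen route offers two carbonyls that are differentiated from the outset (imide against tert-butyl ester) and diastereomers that the auxiliary makes separable.

**Alternative 3:** The C3–C4 bonds are cut, so that both stereocentres of each lactone arise in one sigmatropic event. In the forward key step the bis-ester A5 (two (Z)-configured (R)-allylic esters carrying 2-benzyloxy-3-arylpropanoyl groups, held on the biaryl) is enolised under chelation control with LiN(iPr)2 and silylated with Me3SiCl. Two [3,3] shifts through chair transition states then give the bis(hexenoic acid) A6 with two (E)-propenyl groups.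

- For: the C3/C4 relationship is set by transition-state geometry and not by a substrate facial bias. The C3 oxygen is in place and the most congested bond is formed directly.
- Against: with the chelated enolate the benzyloxy group sits equatorial in the chair. The cis relationship between the C3 oxygen and the C4 arm then requires the ring B methylene to be axial, that is a (Z)-allylic double bond. A5 therefore needs two enantiopure (Z)-configured secondary allylic carbinols on the biaryl. After the rearrangement each propenyl group must be cleaved oxidatively in the presence of six electron-rich rings, reduced and lactonised, and a tertiary benzyl ether must be removed.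
- Comparison: Alternative 3 is stronger in principle on stereocontrol at the C3–C4 bond. It is much longer and has its own oxidant-against-arene problem, on rings that cannot be deactivated at that stage. The chosen route derives C3 from the existing C4 centre in a simple alkylation and exposes only acetate-deactivated rings to one oxidant.

Key step: step 16

## Route

Step 1
Reactants: 1 vanillin (2 equiv)
Product: 2 5,5'-bivanillin (6,6'-dihydroxy-5,5'-dimethoxybiphenyl-3,3'-dicarbaldehyde)
Conditions: Na2S2O8 (0.55 equiv per 1), FeSO4·7H2O (cat.), H2O, 50 °C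
Reagents that add atoms: none
Why: Oxidative phenol coupling of two molecules of 1; one-electron oxidation of the phenol and C–C coupling at C5, the only free position ortho to the hydroxyl (the para position carries the formyl group), should give the symmetrical biaryl, which precipitates from water.

Step 2
Reactants: 2 5,5'-bivanillin
Product: 3 6,6'-bis(benzyloxy)-5,5'-dimethoxybiphenyl-3,3'-dicarbaldehyde
Conditions: BnBr, K2CO3, DMF, 60 °C
Reagents that add atoms: benzyl bromide, BrCc1ccccc1
Why: Williamson ether synthesis on the two phenolates; the benzyl ethers tolerate the hydride, amide-base and carbonate steps that follow.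

Step 3
Reactants: 3 6,6'-bis(benzyloxy)-5,5'-dimethoxybiphenyl-3,3'-dicarbaldehyde
Product: 4 [6,6'-bis(benzyloxy)-5,5'-dimethoxybiphenyl-3,3'-diyl]dimethanol
Conditions: NaBH4, THF/MeOH, 0 °C → rt
Reagents that add atoms: none
Why: Borohydride reduction of two aryl aldehydes to benzylic alcohols; no other reducible group is present.

Step 4
Reactants: 4 [6,6'-bis(benzyloxy)-5,5'-dimethoxybiphenyl-3,3'-diyl]dimethanol
Product: 5 2,2'-bis(benzyloxy)-5,5'-bis(bromomethyl)-3,3'-dimethoxybiphenyl
Conditions: PBr3, CH2Cl2, 0 °C
Reagents that add atoms: phosphorus tribromide, BrP(Br)Br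
Why: Conversion of benzylic alcohols into bromides through their phosphite esters; the electron-rich dibromide is used without storage.

Step 5
Reactants: 6 succinic anhydride
Product: 7 4-(tert-butoxy)-4-oxobutanoic acid
Conditions: t-BuOH, N-hydroxysuccinimide (cat.), DMAP (cat.), Et3N (cat.), toluene, reflux
Reagents that add atoms: tert-butanol, CC(C)(C)O
Why: Nucleophile-catalysed ring opening of a cyclic anhydride by a hindered alcohol gives the half-ester; the second carboxyl stays free for imide formation.

Step 6
Reactants: 7 4-(tert-butoxy)-4-oxobutanoic acid; 8 (S)-4-benzyl-1,3-oxazolidin-2-one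
Product: 10 tert-butyl 4-[(4S)-4-benzyl-2-oxo-1,3-oxazolidin-3-yl]-4-oxobutanoate, via mixed pivalic anhydride 9 (not isolated)
Conditions: t-BuCOCl, Et3N, THF, −20 °C; then LiCl, 8, −20 °C → rt
Reagents that add atoms: pivaloyl chloride, CC(C)(C)C(Cl)=O (its acyl group stays only in intermediate 9)
Why: N-acylation of the oxazolidinone through a mixed anhydride; the auxiliary attacks the unhindered succinyl carbonyl and not the pivaloyl carbonyl.

Step 7
Reactants: 10 tert-butyl 4-[(4S)-4-benzyl-2-oxo-1,3-oxazolidin-3-yl]-4-oxobutanoate (2.4 equiv); 5 2,2'-bis(benzyloxy)-5,5'-bis(bromomethyl)-3,3'-dimethoxybiphenyl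
Product: 12 di-tert-butyl 3,3'-{[6,6'-bis(benzyloxy)-5,5'-dimethoxybiphenyl-3,3'-diyl]bis(methylene)}bis{(3S)-4-[(4S)-4-benzyl-2-oxo-1,3-oxazolidin-3-yl]-4-oxobutanoate}, via sodium enolate 11 (not isolated)
Conditions: NaN(SiMe3)2, THF, −78 °C; then 5, −78 → −30 °C
Reagents that add atoms: sodium bis(trimethylsilyl)amide, C[Si](C)(C)[N-][Si](C)(C)C.[Na+] (sodium stays only in intermediate 11)
Why: Two-directional Evans alkylation; deprotonation occurs α to the more acidic imide carbonyl to give the chelated (Z)-enolate, and each benzylic bromide is attacked from the enolate face away from the auxiliary benzyl group, which sets both new centres (S); any stereoisomeric by-product is a diastereomer and should be removable by chromatography.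

Step 8
Reactants: 12 the bis-imide of step 7
Product: 13 di-tert-butyl 3,3'-{[6,6'-bis(benzyloxy)-5,5'-dimethoxybiphenyl-3,3'-diyl]bis(methylene)}bis[(3S)-4-hydroxybutanoate]
Conditions: LiBH4, H2O (1 equiv per imide), Et2O/THF, 0 °C
Reagents that add atoms: none
Why: Reductive cleavage of N-acyl oxazolidinones; LiBH4 reduces the activated exocyclic imide carbonyl to the primary alcohol and releases 8, whereas the tert-butyl esters are not touched.

Step 9
Reactants: 13 the bis(hydroxy tert-butyl ester) of step 8
Product: 14 4,4'-{[6,6'-bis(benzyloxy)-5,5'-dimethoxybiphenyl-3,3'-diyl]bis(methylene)}bis[(4S)-oxolan-2-one]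
Conditions: TsOH·H2O (cat.), toluene, 80 °C
Reagents that add atoms: none
Why: Acid-catalysed lactonisation; each primary hydroxyl closes onto the tert-butyl ester with loss of tert-butanol, and the C4 centres are not enolisable and keep their configuration.

Step 10
Reactants: 15 4-(benzyloxy)-3-methoxybenzaldehyde
Product: 16 [4-(benzyloxy)-3-methoxyphenyl]methanol
Conditions: NaBH4, MeOH, 0 °C
Reagents that add atoms: none
Why: Borohydride reduction of an aryl aldehyde.

Step 11
Reactants: 16 [4-(benzyloxy)-3-methoxyphenyl]methanol
Product: 17 1-(benzyloxy)-4-(bromomethyl)-2-methoxybenzene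
Conditions: PBr3, CH2Cl2, 0 °C
Reagents that add atoms: phosphorus tribromide, BrP(Br)Br
Why: Benzylic alcohol to bromide through the phosphite ester; the bromide is prepared shortly before use.

Step 12
Reactants: 14 the bis-lactone of step 9
Product: 20 4,4'-{[6,6'-bis(benzyloxy)-5,5'-dimethoxybiphenyl-3,3'-diyl]bis(methylene)}bis[(3R,4S)-3-acetyloxolan-2-one], via dilithium bis-enolate 18 (not isolated), via dilithium acylenolate 19 (not isolated)
Conditions: LiN(SiMe3)2 (4.4 equiv), THF, −78 °C; AcCl (2.4 equiv), −78 → −40 °C; aq. NH4Cl
Reagents that add atoms: acetyl chloride, CC(Cl)=O; lithium bis(trimethylsilyl)amide, C[Si](C)(C)[N-][Si](C)(C)C.[Li+] (lithium stays only in intermediates 18 and 19)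
Why: Claisen-type C-acylation of lactone enolates; the second equivalent of base converts each β-keto lactone into its enolate as it forms, which protects it from further acylation, and protonation should give mainly the 3,4-trans keto form, whose C3 configuration does not matter for the next step.

Step 13
Reactants: 20 the bis(β-keto lactone) of step 12; 17 1-(benzyloxy)-4-(bromomethyl)-2-methoxybenzene (2.4 equiv)
Product: 21 4,4'-{[6,6'-bis(benzyloxy)-5,5'-dimethoxybiphenyl-3,3'-diyl]bis(methylene)}bis{(3S,4S)-3-acetyl-3-[4-(benzyloxy)-3-methoxybenzyl]oxolan-2-one}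
Conditions: K2CO3, acetone, reflux
Reagents that add atoms: none
Why: C-alkylation of a β-keto lactone under carbonate conditions; the stabilised enolate is planar at C3 with the acetyl group in the plane, so the C4 arm is the only facial bias and the bromide should enter anti to it, which puts the ring A methylene trans and the acetyl cis to the C4 arm at both lactones.

Step 14
Reactants: 21 the tetrabenzyl bis(quaternary ketone) of step 13
Product: 22 4,4'-{[6,6'-dihydroxy-5,5'-dimethoxybiphenyl-3,3'-diyl]bis(methylene)}bis[(3S,4S)-3-acetyl-3-(4-hydroxy-3-methoxybenzyl)oxolan-2-one]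
Conditions: H2 (1 atm), 10% Pd/C, EtOAc/THF, rt
Reagents that add atoms: none
Why: Hydrogenolysis of four aryl benzyl ethers; the aliphatic ketones, the lactones and the non-enolisable C3 centres are inert under these neutral conditions.

Step 15
Reactants: 22 the tetraphenol of step 14
Product: 23 4,4'-{[6,6'-diacetoxy-5,5'-dimethoxybiphenyl-3,3'-diyl]bis(methylene)}bis[(3S,4S)-3-acetyl-3-(4-acetoxy-3-methoxybenzyl)oxolan-2-one]
Conditions: Ac2O, pyridine, DMAP (cat.), CH2Cl2, 0 °C → rt
Reagents that add atoms: acetic anhydride, CC(=O)OC(C)=O
Why: Acetylation of the four phenols; the acyloxy groups make the rings poorer nucleophiles for the peracid step and are removed together with the C3 acetates at the end.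

Step 16
Reactants: 23 the tetraacetate bis(methyl ketone) of step 15
Product: 24 4,4'-{[6,6'-diacetoxy-5,5'-dimethoxybiphenyl-3,3'-diyl]bis(methylene)}bis[(3R,4R)-3-acetoxy-3-(4-acetoxy-3-methoxybenzyl)oxolan-2-one]
Conditions: (CF3CO)2O, urea·H2O2, Na2HPO4, CH2Cl2, 0 °C → rt
Reagents that add atoms: trifluoroperacetic acid, OOC(=O)C(F)(F)F, made in the flask from trifluoroacetic anhydride, O=C(OC(=O)C(F)(F)F)C(F)(F)F, and urea–hydrogen peroxide, NC(N)=O.OO (one peroxide oxygen enters each C3–O–acetyl unit)
Why: Double Baeyer–Villiger oxidation: CF3CO3H adds to each acetyl carbonyl to give a peroxy hemiketal (Criegee adduct), and the C3–C(acyl) bond antiperiplanar to the O–O bond shifts to oxygen as trifluoroacetate leaves, a concerted 1,2-shift in which C3 keeps its configuration. The closest known reaction type is the Baeyer–Villiger oxidation of α,α-disubstituted β-keto esters and 2,2-disubstituted 1,3-diketones to α-acyloxy carbonyl compounds. No ring is closed and no stereocentre is made from a prochiral atom; each C3 carbinol centre is the C3 centre of 23 carried over with retention, so its configuration is controlled by the benzylation of step 13 (acetyl cis to the C4 arm becomes acetoxy cis to the C4 arm, and the descriptor changes from S to R only because the priorities change). The first selectivity needed is migration of C3 and not of methyl, which the full substitution of C3 should secure, since it stabilises the developing positive charge far better than methyl even with the lactone carbonyl attached. The second is oxidation of the ketones and not of the arenes; in 23 each ring carries an acyloxy group in place of an ether and only one methoxy donor, which lowers its reactivity toward the electrophilic peracid, and Na2HPO4 removes CF3CO2H so that acid-promoted ring hydroxylation is suppressed. The two ketones are remote from each other and should react independently, and the quaternary C3 centres cannot enolise, so no epimerisation is possible before or after the shift.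

Step 17
Reactants: 24 the hexaacetate of step 16
Product: 25 bis-5,5-nortrachelogenin, 4,4'-{[6,6'-dihydroxy-5,5'-dimethoxybiphenyl-3,3'-diyl]bis(methylene)}bis[(3R,4R)-3-hydroxy-3-(4-hydroxy-3-methoxybenzyl)oxolan-2-one]
Conditions: K2CO3, MeOH, 0 °C → rt, under argon; then 1 M HCl to pH 3
Reagents that add atoms: none
Why: Base-mediated transesterification removes the four aryl acetates and the two activated α-acyloxy-lactone acetates as methyl acetate; any lactone opened by methoxide should close again on acidification, and neither C3 (no hydrogen) nor C4 (not α to a carbonyl) can epimerise.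

## Compound list

1 | vanillin (4-hydroxy-3-methoxybenzaldehyde) | COc1cc(C=O)ccc1O | starting material
2 | 5,5'-bivanillin (6,6'-dihydroxy-5,5'-dimethoxybiphenyl-3,3'-dicarbaldehyde) | COc1cc(C=O)cc(c1O)-c1cc(C=O)cc(OC)c1O | intermediate
3 | 6,6'-bis(benzyloxy)-5,5'-dimethoxybiphenyl-3,3'-dicarbaldehyde | COc1cc(C=O)cc(c1OCc1ccccc1)-c1cc(C=O)cc(OC)c1OCc1ccccc1 | intermediate
4 | [6,6'-bis(benzyloxy)-5,5'-dimethoxybiphenyl-3,3'-diyl]dimethanol | COc1cc(CO)cc(c1OCc1ccccc1)-c1cc(CO)cc(OC)c1OCc1ccccc1 | intermediate
5 | 2,2'-bis(benzyloxy)-5,5'-bis(bromomethyl)-3,3'-dimethoxybiphenyl | COc1cc(CBr)cc(c1OCc1ccccc1)-c1cc(CBr)cc(OC)c1OCc1ccccc1 | intermediate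
6 | succinic anhydride | O=C1CCC(=O)O1 | starting material
7 | 4-(tert-butoxy)-4-oxobutanoic acid | CC(C)(C)OC(=O)CCC(=O)O | intermediate
8 | (S)-4-benzyl-1,3-oxazolidin-2-one | O=C1N[C@@H](Cc2ccccc2)CO1 | starting material
9 | 4-(tert-butoxy)-4-oxobutanoic pivalic anhydride | CC(C)(C)OC(=O)CCC(=O)OC(=O)C(C)(C)C | intermediate (not isolated)
10 | tert-butyl 4-[(4S)-4-benzyl-2-oxo-1,3-oxazolidin-3-yl]-4-oxobutanoate | CC(C)(C)OC(=O)CCC(=O)N1C(=O)OC[C@@H]1Cc1ccccc1 | intermediate
11 | sodium (Z)-enolate of 10 | [Na+].CC(C)(C)OC(=O)C/C=C(\[O-])N1C(=O)OC[C@@H]1Cc1ccccc1 | intermediate (not isolated)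
12 | di-tert-butyl 3,3'-{[6,6'-bis(benzyloxy)-5,5'-dimethoxybiphenyl-3,3'-diyl]bis(methylene)}bis{(3S)-4-[(4S)-4-benzyl-2-oxo-1,3-oxazolidin-3-yl]-4-oxobutanoate} | CC(C)(C)OC(=O)C[C@H](Cc1cc(OC)c(OCc2ccccc2)c(c1)-c1cc(C[C@@H](CC(=O)OC(C)(C)C)C(=O)N2C(=O)OC[C@@H]2Cc2ccccc2)cc(OC)c1OCc1ccccc1)C(=O)N1C(=O)OC[C@@H]1Cc1ccccc1 | intermediate
13 | di-tert-butyl 3,3'-{[6,6'-bis(benzyloxy)-5,5'-dimethoxybiphenyl-3,3'-diyl]bis(methylene)}bis[(3S)-4-hydroxybutanoate] | CC(C)(C)OC(=O)C[C@@H](CO)Cc1cc(OC)c(OCc2ccccc2)c(c1)-c1cc(C[C@@H](CC(=O)OC(C)(C)C)CO)cc(OC)c1OCc1ccccc1 | intermediate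
14 | 4,4'-{[6,6'-bis(benzyloxy)-5,5'-dimethoxybiphenyl-3,3'-diyl]bis(methylene)}bis[(4S)-oxolan-2-one] (bis-lactone) | O=C1OC[C@H](C1)Cc1cc(OC)c(OCc2ccccc2)c(c1)-c1cc(C[C@@H]2COC(=O)C2)cc(OC)c1OCc1ccccc1 | intermediate
15 | 4-(benzyloxy)-3-methoxybenzaldehyde | COc1cc(C=O)ccc1OCc1ccccc1 | starting material
16 | [4-(benzyloxy)-3-methoxyphenyl]methanol | COc1cc(CO)ccc1OCc1ccccc1 | intermediate
17 | 1-(benzyloxy)-4-(bromomethyl)-2-methoxybenzene | COc1cc(CBr)ccc1OCc1ccccc1 | intermediate
18 | dilithium bis(lactone enolate) of 14 | [Li+].[Li+].[O-]C1=C[C@@H](CO1)Cc1cc(OC)c(OCc2ccccc2)c(c1)-c1cc(C[C@@H]2COC([O-])=C2)cc(OC)c1OCc1ccccc1 | intermediate (not isolated)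
19 | dilithium bis(enolate) of 20 | [Li+].[Li+].CC([O-])=C1C(=O)OC[C@H]1Cc1cc(OC)c(OCc2ccccc2)c(c1)-c1cc(C[C@@H]2COC(=O)C2=C(C)[O-])cc(OC)c1OCc1ccccc1 | intermediate (not isolated)
20 | 4,4'-{[6,6'-bis(benzyloxy)-5,5'-dimethoxybiphenyl-3,3'-diyl]bis(methylene)}bis[(3R,4S)-3-acetyloxolan-2-one], acetyl trans to the C4 arm | CC(=O)[C@@H]1C(=O)OC[C@H]1Cc1cc(OC)c(OCc2ccccc2)c(c1)-c1cc(C[C@@H]2COC(=O)[C@H]2C(C)=O)cc(OC)c1OCc1ccccc1 | intermediate
21 | 4,4'-{[6,6'-bis(benzyloxy)-5,5'-dimethoxybiphenyl-3,3'-diyl]bis(methylene)}bis{(3S,4S)-3-acetyl-3-[4-(benzyloxy)-3-methoxybenzyl]oxolan-2-one}, acetyl cis to the C4 arm | COc1cc(C[C@]2(C(C)=O)C(=O)OC[C@H]2Cc2cc(OC)c(OCc3ccccc3)c(-c3cc(C[C@@H]4COC(=O)[C@@]4(C(C)=O)Cc4ccc(OCc5ccccc5)c(OC)c4)cc(OC)c3OCc3ccccc3)c2)ccc1OCc1ccccc1 | intermediate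
22 | 4,4'-{[6,6'-dihydroxy-5,5'-dimethoxybiphenyl-3,3'-diyl]bis(methylene)}bis[(3S,4S)-3-acetyl-3-(4-hydroxy-3-methoxybenzyl)oxolan-2-one] | COc1cc(C[C@]2(C(C)=O)C(=O)OC[C@H]2Cc2cc(OC)c(O)c(-c3cc(C[C@@H]4COC(=O)[C@@]4(C(C)=O)Cc4ccc(O)c(OC)c4)cc(OC)c3O)c2)ccc1O | intermediate
23 | 4,4'-{[6,6'-diacetoxy-5,5'-dimethoxybiphenyl-3,3'-diyl]bis(methylene)}bis[(3S,4S)-3-acetyl-3-(4-acetoxy-3-methoxybenzyl)oxolan-2-one] | COc1cc(C[C@]2(C(C)=O)C(=O)OC[C@H]2Cc2cc(OC)c(OC(C)=O)c(-c3cc(C[C@@H]4COC(=O)[C@@]4(C(C)=O)Cc4ccc(OC(C)=O)c(OC)c4)cc(OC)c3OC(C)=O)c2)ccc1OC(C)=O | intermediate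
24 | 4,4'-{[6,6'-diacetoxy-5,5'-dimethoxybiphenyl-3,3'-diyl]bis(methylene)}bis[(3R,4R)-3-acetoxy-3-(4-acetoxy-3-methoxybenzyl)oxolan-2-one] | COc1cc(C[C@]2(OC(C)=O)C(=O)OC[C@H]2Cc2cc(OC)c(OC(C)=O)c(-c3cc(C[C@@H]4COC(=O)[C@@]4(OC(C)=O)Cc4ccc(OC(C)=O)c(OC)c4)cc(OC)c3OC(C)=O)c2)ccc1OC(C)=O | intermediate
25 | bis-5,5-nortrachelogenin, 4,4'-{[6,6'-dihydroxy-5,5'-dimethoxybiphenyl-3,3'-diyl]bis(methylene)}bis[(3R,4R)-3-hydroxy-3-(4-hydroxy-3-methoxybenzyl)oxolan-2-one] | COc1cc(C[C@]2(O)C(=O)OC[C@H]2Cc2cc(OC)c(O)c(-c3cc(C[C@@H]4COC(=O)[C@@]4(O)Cc4ccc(O)c(OC)c4)cc(OC)c3O)c2)ccc1O | target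

## Step count and least certain steps

Total step count: 17. Longest linear sequence: 13 steps (steps 1–4, 7–9 and 12–17, from vanillin).

**Step 16 (key step).** The ketones are hindered, each flanked by a quaternary carbon with two arylmethyl groups. Slow formation of the peroxy adduct would give the peracid time to hydroxylate the methoxy-bearing rings, and one of the two ketones could remain unchanged. A share of methyl migration is also conceivable, because the migrating C3 carries an electron-withdrawing lactone carbonyl.
Fallback: it sets out from bis-lactone 14 and abandons the carbon-to-oxygen exchange. Double enolate hydroxylation (LiN(SiMe3)2, THF, −78 °C; 2-(phenylsulfonyl)-3-phenyloxaziridine) would give the bis(3-hydroxy lactone) F1, with oxygen mainly anti to the arm; this C3 configuration is erased in the next operation. Fourfold deprotonation (LiN(SiMe3)2, THF/DMPU, −78 → −20 °C) and alkylation of both alkoxide–enolates by bromide 17 anti to the C4 arms would give tetra-O-benzyl bis-5,5-nortrachelogenin F2 (the same structure as A2). Hydrogenolysis (H2, Pd/C, EtOAc/THF) comes back to the route at target 25.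

**Step 13 (the fallback also bypasses step 12).** The facial selectivity may be lower than needed, because the arm that shields the enolate is conformationally mobile, and the loss counts at both lactones. The ambident enolate may also be benzylated on oxygen by the reactive, electron-rich bromide. In step 12 itself, O-acylation or incomplete double acylation is possible.
Fallback: it sets out from bis-lactone 14 and replaces the stabilised enolate by a chelated alkoxide–enolate. A double aldol addition to acetaldehyde (LiN(iPr)2, THF, −78 °C; CH3CHO) would give the bis[3-(1-hydroxyethyl) lactone] F3 as a mixture at the carbinol centres. Double deprotonation of each half (LiN(iPr)2, THF/DMPU, −78 → −30 °C) and C-benzylation with 17 anti to the C4 arm would give the bis[3-(1-hydroxyethyl)-3-(arylmethyl) lactone] F4. Oxidation of both carbinols with Dess–Martin periodinane comes back to the route at diketone 21. The carbinol centres are mixtures and may themselves influence the alkylation, so this path is not free of selectivity questions either.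

**Step 7.** The second alkylation may be slower than decomposition of the sodium enolate or of the mono-alkylated benzylic bromide, which would leave mono-adduct. The per-site selectivity is multiplied over two sites.
Fallback: it sets out from dialdehyde 3 and sets the C4 centres by catalysis. A double Stobbe condensation with dimethyl succinate (t-BuOK, t-BuOH) would give the bis[(E)-arylidene succinic half-ester] F5. Asymmetric hydrogenation ([Rh(cod)2]BF4 with the enantiomer of a bisphospholane ligand of the DuPhos type that delivers the (S) acid, H2, MeOH) would give the bis[(S)-arylmethyl succinic half-ester] F6. Reduction of the methyl esters in the presence of the carboxylates (Ca(BH4)2 from CaCl2 and NaBH4, EtOH) and acidification would close both lactones and come back to the route at bis-lactone 14.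

**Step 17.** Methanolysis of the two hindered tertiary acetates may lag behind that of the aryl acetates. Longer exposure to base would keep the lactones open and expose the 2,2'-biphenolate to air oxidation.
Fallback: it sets out from hexaacetate 24 and opens the lactones on purpose. Saponification of all eight ester groups (LiOH, degassed THF/H2O, 0 °C → rt) and acidification would give the bis(dihydroxy acid) F7. Acid-catalysed relactonisation (TsOH·H2O cat., THF, rt) comes back to the route at target 25.

## Further compounds

F1 | step 16 | 4,4'-{[6,6'-bis(benzyloxy)-5,5'-dimethoxybiphenyl-3,3'-diyl]bis(methylene)}bis[(3S,4R)-3-hydroxyoxolan-2-one], hydroxyl trans to the C4 arm | O[C@@H]1C(=O)OC[C@H]1Cc1cc(OC)c(OCc2ccccc2)c(c1)-c1cc(C[C@@H]2COC(=O)[C@H]2O)cc(OC)c1OCc1ccccc1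
F2 | step 16 | tetra-O-benzyl bis-5,5-nortrachelogenin | COc1cc(C[C@]2(O)C(=O)OC[C@H]2Cc2cc(OC)c(OCc3ccccc3)c(-c3cc(C[C@@H]4COC(=O)[C@@]4(O)Cc4ccc(OCc5ccccc5)c(OC)c4)cc(OC)c3OCc3ccccc3)c2)ccc1OCc1ccccc1
F3 | step 13 | 4,4'-{[6,6'-bis(benzyloxy)-5,5'-dimethoxybiphenyl-3,3'-diyl]bis(methylene)}bis[(3R,4S)-3-(1-hydroxyethyl)oxolan-2-one], carbinol centres as a mixture | CC(O)[C@@H]1C(=O)OC[C@H]1Cc1cc(OC)c(OCc2ccccc2)c(c1)-c1cc(C[C@@H]2COC(=O)[C@H]2C(C)O)cc(OC)c1OCc1ccccc1
F4 | step 13 | 4,4'-{[6,6'-bis(benzyloxy)-5,5'-dimethoxybiphenyl-3,3'-diyl]bis(methylene)}bis{(3S,4S)-3-[4-(benzyloxy)-3-methoxybenzyl]-3-(1-hydroxyethyl)oxolan-2-one}, carbinol centres as a mixture | COc1cc(C[C@]2(C(C)O)C(=O)OC[C@H]2Cc2cc(OC)c(OCc3ccccc3)c(-c3cc(C[C@@H]4COC(=O)[C@@]4(C(C)O)Cc4ccc(OCc5ccccc5)c(OC)c4)cc(OC)c3OCc3ccccc3)c2)ccc1OCc1ccccc1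
F5 | step 7 | (3E,3'E)-4,4'-[6,6'-bis(benzyloxy)-5,5'-dimethoxybiphenyl-3,3'-diyl]bis[3-(methoxycarbonyl)but-3-enoic acid] | COC(=O)/C(CC(=O)O)=C/c1cc(OC)c(OCc2ccccc2)c(c1)-c1cc(/C=C(\CC(=O)O)C(=O)OC)cc(OC)c1OCc1ccccc1
F6 | step 7 | (3S,3'S)-4,4'-[6,6'-bis(benzyloxy)-5,5'-dimethoxybiphenyl-3,3'-diyl]bis[3-(methoxycarbonyl)butanoic acid] | COC(=O)[C@H](CC(=O)O)Cc1cc(OC)c(OCc2ccccc2)c(c1)-c1cc(C[C@@H](CC(=O)O)C(=O)OC)cc(OC)c1OCc1ccccc1
F7 | step 17 | 3,3'-{[6,6'-dihydroxy-5,5'-dimethoxybiphenyl-3,3'-diyl]bis(methylene)}bis[(2R,3R)-2,4-dihydroxy-2-(4-hydroxy-3-methoxybenzyl)butanoic acid] | COc1cc(C[C@](O)(C(=O)O)[C@@H](CO)Cc2cc(OC)c(O)c(-c3cc(C[C@H](CO)[C@@](O)(C(=O)O)Cc4ccc(O)c(OC)c4)cc(OC)c3O)c2)ccc1O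
A1 | alternative 1 | 4,4'-{[6,6'-bis(benzyloxy)-5,5'-dimethoxybiphenyl-3,3'-diyl]bis(methylene)}bis[(4R)-3-hydroxyoxolan-2-one], either C3 epimer | OC1C(=O)OC[C@H]1Cc1cc(OC)c(OCc2ccccc2)c(c1)-c1cc(C[C@@H]2COC(=O)C2O)cc(OC)c1OCc1ccccc1
A2 | alternative 1 | tetra-O-benzyl bis-5,5-nortrachelogenin | COc1cc(C[C@]2(O)C(=O)OC[C@H]2Cc2cc(OC)c(OCc3ccccc3)c(-c3cc(C[C@@H]4COC(=O)[C@@]4(O)Cc4ccc(OCc5ccccc5)c(OC)c4)cc(OC)c3OCc3ccccc3)c2)ccc1OCc1ccccc1
A3 | alternative 2 | dimethyl (R)-malate | COC(=O)C[C@@H](O)C(=O)OC
A4 | alternative 2 | tetramethyl bis[(2R,3S)-3-(arylmethyl)malate] on the 6,6'-bis(benzyloxy)-5,5'-dimethoxybiphenyl-3,3'-diyl core | COC(=O)[C@H](O)[C@@H](C(=O)OC)Cc1cc(OC)c(OCc2ccccc2)c(c1)-c1cc(C[C@H](C(=O)OC)[C@@H](O)C(=O)OC)cc(OC)c1OCc1ccccc1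
A5 | alternative 3 | bis[(2R,3Z)-pent-3-en-2-yl 2-(benzyloxy)-3-(4-benzyloxy-3-methoxyphenyl)propanoate] joined through C5 of each pentenyl chain to the 6,6'-bis(benzyloxy)-5,5'-dimethoxybiphenyl-3,3'-diyl core, ester α-centres unspecified | C[C@H](/C=C\Cc1cc(OC)c(OCc2ccccc2)c(c1)-c1cc(C/C=C\[C@@H](C)OC(=O)C(Cc2ccc(OCc3ccccc3)c(OC)c2)OCc2ccccc2)cc(OC)c1OCc1ccccc1)OC(=O)C(Cc1ccc(OCc2ccccc2)c(OC)c1)OCc1ccccc1
A6 | alternative 3 | bis[(2R,3R,4E)-2-benzyloxy-2-(4-benzyloxy-3-methoxybenzyl)-3-(arylmethyl)hex-4-enoic acid] on the same core | COc1cc(C[C@](OCc2ccccc2)(C(=O)O)[C@@H](/C=C/C)Cc2cc(OC)c(OCc3ccccc3)c(c2)-c2cc(C[C@H](/C=C/C)[C@@](OCc3ccccc3)(C(=O)O)Cc3ccc(OCc4ccccc4)c(OC)c3)cc(OC)c2OCc2ccccc2)ccc1OCc1ccccc1
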